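Ring B (C5–C6–C7–C8–C9–C10) is cut into an acetone-like C5–C6–C7 unit and a C8–C9–C10 unit in which C8, the later exocyclic methylene carbon, is an acyl carbon and C10 the β-carbon of an alkylidene. Because C19 on C4 is 1,3 to C6, the acetone unit is locked as an enol lactone with C19. One acid-mediated operation on this monocyclic enol lactone, which carries an alkylidenesuccinic anhydride, closes ring A through C5–C10 and ring B through C7–C8, sets C5 and C10 from C4, and leaves the C6 oxygen β to the C8 ketone, which later expels it.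

Key step: step 7

Remark: carbons are numbered as in the labdane skeleton of the target (C1–C10 decalin, C11–C12 side chain, C13–C16 butenolide, C17 exocyclic methylene, C18 methyl on C4, C19 oxygenated carbon on C4, C20 methyl on C10); commercial 2,6-dimethylcyclohexanone is used as its cis/trans mixture.

Step 1
Reactants: 1 2,6-dimethylcyclohexan-1-one
Product: 2 2,6-dimethylcyclohex-1-en-1-yl prop-2-en-1-yl carbonate
Conditions: LiN(SiMe3)2, THF, −78 °C; then allyl chloroformate, −78 °C to rt
Reagents that add atoms: allyl chloroformate (C=CCOC(=O)Cl)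
Why: Enolate O-acylation (the ketone has only one enolate regiochemistry) should give the allyl enol carbonate, and any C-acylated β-keto ester isomer converges to the same product in step 2.

Step 2
Reactants: 2 2,6-dimethylcyclohex-1-en-1-yl prop-2-en-1-yl carbonate
Product: 3 (2R)-2,6-dimethyl-2-(prop-2-en-1-yl)cyclohexan-1-one
Conditions: Pd2(dba)3 (2.5 mol%), (R)-t-Bu-PHOX (6 mol%), THF, 25 °C
Reagents that add atoms: none
Why: Palladium-catalysed decarboxylative asymmetric allylic alkylation, in which loss of CO2 gives a PHOX-bound palladium allyl enolate whose C-allylation should set the quaternary carbon (C4 of the target) as R under ligand control, the C6 methine remaining an inconsequential epimer mixture.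

Step 3
Reactants: 3 (2R)-2,6-dimethyl-2-(prop-2-en-1-yl)cyclohexan-1-one
Product: 4 (2R)-2-methyl-6-oxo-2-(prop-2-en-1-yl)heptanoic acid
Conditions: O2 (1 atm), KOtBu (3 equiv), t-BuOH/THF, 0 °C to rt; then aq. HCl
Reagents that add atoms: dioxygen (O=O)
Why: Base-mediated autoxidative ketone cleavage, in which the only enolisable carbon (the methine) is oxygenated to an α-hydroperoxide that closes onto the carbonyl and fragments to the C19 acid on the untouched quaternary centre and the methyl ketone carrying C10 and C20.

Step 4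
Reactants: 4 (2R)-2-methyl-6-oxo-2-(prop-2-en-1-yl)heptanoic acid, 5 diethyl butanedioate
Product: 7 2-[(6R)-6-carboxy-6-methylnon-8-en-2-ylidene]butanedioic acid, via Stobbe half-ester 6 (not isolated)
Conditions: KOtBu (4 equiv), t-BuOH, 80 °C; then KOH, EtOH/H2O, reflux; then aq. HCl
Reagents that add atoms: potassium hydroxide ([K+].[OH-])
Why: Stobbe condensation of the methyl ketone with the succinate enolate (through the paraconic lactone) should attach C8, C9, C11 and C12 in one step and saponification frees the carboxyl groups, the alkene geometry and position being irrelevant because C9 and C10 become sp3 in step 7.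

Step 5
Reactants: 7 2-[(6R)-6-carboxy-6-methylnon-8-en-2-ylidene]butanedioic acid
Product: 8 2-[(6R)-6-carboxy-6-methyl-8-oxononan-2-ylidene]butanedioic acid
Conditions: PdCl2 (10 mol%), CuCl (1 equiv), O2 (1 atm), DMF/H2O (7:1), rt
Reagents that add atoms: water (O)
Why: Wacker oxidation should convert only the terminal allyl alkene, with Markovnikov selectivity, into the methyl ketone C6(=O)–C7 (any ene-lactone formed by carboxylate attack has the same oxidation level and converges in step 6), the electron-poor tetrasubstituted alkene being inert.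

Step 6
Reactants: 8 2-[(6R)-6-carboxy-6-methyl-8-oxononan-2-ylidene]butanedioic acid
Product: 9 (3R)-3-[4-(2,5-dioxooxolan-3-ylidene)pentyl]-3,5-dimethylfuran-2(3H)-one
Conditions: Ac2O, NaOAc, 100 °C
Reagents that add atoms: none
Why: Two dehydrations by acetic anhydride should close the succinic anhydride and turn the γ-keto acid into its enol lactone, the endocyclic C5=C6 isomer being favoured because the quaternary C4 cannot conjugate.

Step 7
Reactants: 9 (3R)-3-[4-(2,5-dioxooxolan-3-ylidene)pentyl]-3,5-dimethylfuran-2(3H)-one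
Product: 11 19,6-enol lactone of (4R,5S,9S,10R)-6-hydroxy-8-oxo-13,14,15,16,17-pentanorlabd-6-ene-12,19-dioic acid, via ring-A-closed exocyclic enol lactone 10 (not isolated)
Conditions: TfOH (3 equiv), CH2Cl2 (0.01 M), −20 °C to 0 °C; then pyridine
Reagents that add atoms: none
Why: Proposed new method: TfOH protonates the C8 carbonyl of the alkylidenesuccinic anhydride so that C10 becomes a tertiary cationic centre, which the C5=C6 enol lactone attacks (ring A, 6-exo-trig at C10, enol-exo); the acyloxocarbenium ion at C6 then loses a C7 proton to the exocyclic enol lactone, whose C7 attacks the acid-activated anhydride carbonyl C8 (ring B, 6-exo-trig acylation, enol-endo) and releases the C12 carboxyl group. The closest known reaction types are the base-mediated consecutive Michael–Claisen [3+3] annulation of a ketone (α and α′ carbons) with an α,β-unsaturated ester to a cyclohexane-1,3-dione, the Lewis-acid Mukaiyama–Michael addition to alkylidene malonates, and the acid-promoted C-acylation of enol esters by anhydrides. C5 is set by the tether, because the new ring must be cis-fused to the planar furanone, so C10 adds to the face of C5 that carries the C3 chain. C10 is set in a chair transition state in which the lactone carbonyl C19 is held pseudo-axial and the small C20 methyl, not the bulky anhydride-bearing C9, takes the axial site syn to C19, which leads to the trans ring fusion. C9 is not controlled (drawn as its equatorial epimer) and is corrected later because it is α to the C8 ketone. The step needs attack through C5 before C7 and acylation by C8 rather than C12, and both follow from ring size (six-membered against eight- and seven-membered closure).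

Step 8
Reactants: 11 19,6-enol lactone of (4R,5S,9S,10R)-6-hydroxy-8-oxo-13,14,15,16,17-pentanorlabd-6-ene-12,19-dioic acid
Product: 14 (4R,5S,9S,10R)-8-oxo-13,14,15,16,17-pentanorlabdane-12,19-dioic acid, via saturated 19,6-lactone 12 (not isolated), via C6–C7 enone diacid 13 (not isolated)
Conditions: H2 (1 atm), 10% Pd/C, EtOAc, rt; then DBU (3 equiv), H2 continued; then aq. HCl
Reagents that add atoms: none
Why: Hydrogenation of the push–pull C6=C7 bond should give a β-acyloxy ketone from which DBU expels the C19 carboxylate by E1cB elimination, and hydrogenation of the resulting enone removes the C6 oxygen tracelessly while C9 can equilibrate to the equatorial epimer α to the ketone.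

Step 9
Reactants: 14 (4R,5S,9S,10R)-8-oxo-13,14,15,16,17-pentanorlabdane-12,19-dioic acid
Product: 15 (4R,5S,9R,10S)-13,14,15,16-tetranorlabd-8(17)-ene-12,19-dioic acid
Conditions: Ph3PCH3Br (5 equiv), KOtBu (7 equiv), THF, 0 to 65 °C; then aq. HCl
Reagents that add atoms: methyltriphenylphosphonium bromide (C[P+](c1ccccc1)(c1ccccc1)c1ccccc1.[Br-])
Why: Wittig methylenation of the C8 ketone (the carboxylates are inert) should install C17 as the exocyclic methylene, the basic ylide keeping C9 at its thermodynamic equatorial configuration.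

Step 10
Reactants: 15 (4R,5S,9R,10S)-13,14,15,16-tetranorlabd-8(17)-ene-12,19-dioic acid
Product: 16 (4R,5S,9R,10S)-13,14,15,16-tetranorlabd-8(17)-ene-12,19-diol
Conditions: LiAlH4, THF, 0 °C to reflux; then aq. NaOH
Reagents that add atoms: none
Why: Hydride reduction should convert both carboxylic acids into primary alcohols and leave the 1,1-disubstituted alkene untouched.

Step 11
Reactants: 16 (4R,5S,9R,10S)-13,14,15,16-tetranorlabd-8(17)-ene-12,19-diol
Product: 17 (4R,5S,9R,10S)-12-iodo-13,14,15,16-tetranorlabd-8(17)-en-19-ol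
Conditions: I2 (1.1 equiv), PPh3, imidazole, CH2Cl2, 0 °C
Reagents that add atoms: iodine (II)
Why: Appel iodination ends in an SN2 displacement, so the unhindered C12 alcohol should react while the neopentyl, axial C19 alcohol does not.

Step 12
Reactants: 17 (4R,5S,9R,10S)-12-iodo-13,14,15,16-tetranorlabd-8(17)-en-19-ol
Product: 18 (4R,5S,9R,10S)-12-iodo-13,14,15,16-tetranorlabd-8(17)-en-19-yl acetate
Conditions: Ac2O, pyridine, DMAP (cat.), CH2Cl2, rt
Reagents that add atoms: acetic anhydride (CC(=O)OC(C)=O)
Why: Nucleophile-catalysed acetylation of the remaining primary alcohol should give the C19 acetate, the primary iodide being inert under these conditions.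

Step 13
Reactants: 18 (4R,5S,9R,10S)-12-iodo-13,14,15,16-tetranorlabd-8(17)-en-19-yl acetate, 19 3-bromofuran-2(5H)-one
Product: 21 (4R,5S,9R,10S)-19-acetoxylabda-8(17),13-dien-16,15-olide, via alkylzinc iodide 20 (not isolated)
Conditions: Zn dust, LiCl, THF, 40 °C; then 19, Pd2(dba)3 (2.5 mol%), SPhos (10 mol%), THF, rt
Reagents that add atoms: none
Why: Zinc insertion into the primary C–I bond tolerates the acetate, and Negishi coupling of the alkylzinc iodide with the α-bromobutenolide should form C12–C13 with the butenolide double bond already in place.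

Compound list
1 | 2,6-dimethylcyclohexan-1-one (cis/trans mixture) | CC1CCCC(C)C1=O | starting material
2 | 2,6-dimethylcyclohex-1-en-1-yl prop-2-en-1-yl carbonate (racemic) | C=CCOC(=O)OC1=C(C)CCCC1C | intermediate
3 | (2R)-2,6-dimethyl-2-(prop-2-en-1-yl)cyclohexan-1-one (both C6 epimers) | C=CC[C@@]1(C)CCCC(C)C1=O | intermediate
4 | (2R)-2-methyl-6-oxo-2-(prop-2-en-1-yl)heptanoic acid | C=CC[C@@](C)(CCCC(C)=O)C(=O)O | intermediate
5 | diethyl butanedioate (diethyl succinate) | CCOC(=O)CCC(=O)OCC | starting material
6 | 1-ethyl hydrogen 2-[(6R)-6-carboxy-6-methylnon-8-en-2-ylidene]butanedioate (Stobbe half-ester, alkene isomers) | C=CC[C@@](C)(CCCC(C)=C(CC(=O)O)C(=O)OCC)C(=O)O | intermediate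
7 | 2-[(6R)-6-carboxy-6-methylnon-8-en-2-ylidene]butanedioic acid (alkene isomers) | C=CC[C@@](C)(CCCC(C)=C(CC(=O)O)C(=O)O)C(=O)O | intermediate
8 | 2-[(6R)-6-carboxy-6-methyl-8-oxononan-2-ylidene]butanedioic acid (alkene isomers) | CC(=O)C[C@@](C)(CCCC(C)=C(CC(=O)O)C(=O)O)C(=O)O | intermediate
9 | (3R)-3-[4-(2,5-dioxooxolan-3-ylidene)pentyl]-3,5-dimethylfuran-2(3H)-one | CC1=C[C@@](C)(CCCC(C)=C2CC(=O)OC2=O)C(=O)O1 | intermediate
10 | (3aS,4R,7aR)-4-(2,5-dioxooxolan-3-yl)-4,7a-dimethyl-3-methylidenehexahydro-2-benzofuran-1(3H)-one (both epimers at the oxolane carbon, C9) | C=C1OC(=O)[C@]2(C)CCC[C@@](C)(C3CC(=O)OC3=O)[C@H]12 | intermediate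
11 | 19,6-enol lactone of (4R,5S,9S,10R)-6-hydroxy-8-oxo-13,14,15,16,17-pentanorlabd-6-ene-12,19-dioic acid (C12 acid free; C9 drawn equatorial) | O=C1OC2=CC(=O)[C@@H](CC(=O)O)[C@]3(C)CCC[C@]1(C)[C@@H]23 | intermediate
12 | (4R,5S,6S,9S,10R)-6-hydroxy-8-oxo-13,14,15,16,17-pentanorlabdane-12,19-dioic acid 19,6-lactone | O=C1O[C@H]2CC(=O)[C@@H](CC(=O)O)[C@]3(C)CCC[C@]1(C)[C@@H]23 | intermediate
13 | (4R,5S,9S,10R)-8-oxo-13,14,15,16,17-pentanorlabd-6-ene-12,19-dioic acid | OC(=O)C[C@@H]1C(=O)C=C[C@@H]2[C@](C)(C(=O)O)CCC[C@@]12C | intermediate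
14 | (4R,5S,9S,10R)-8-oxo-13,14,15,16,17-pentanorlabdane-12,19-dioic acid (trans-decalin, C19 acid axial, side chain equatorial) | OC(=O)C[C@@H]1C(=O)CC[C@@H]2[C@](C)(C(=O)O)CCC[C@@]12C | intermediate
15 | (4R,5S,9R,10S)-13,14,15,16-tetranorlabd-8(17)-ene-12,19-dioic acid | OC(=O)C[C@@H]1C(=C)CC[C@@H]2[C@](C)(C(=O)O)CCC[C@@]12C | intermediate
16 | (4R,5S,9R,10S)-13,14,15,16-tetranorlabd-8(17)-ene-12,19-diol | OCC[C@@H]1C(=C)CC[C@@H]2[C@](C)(CO)CCC[C@@]12C | intermediate
17 | (4R,5S,9R,10S)-12-iodo-13,14,15,16-tetranorlabd-8(17)-en-19-ol | ICC[C@@H]1C(=C)CC[C@@H]2[C@](C)(CO)CCC[C@@]12C | intermediate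
18 | (4R,5S,9R,10S)-12-iodo-13,14,15,16-tetranorlabd-8(17)-en-19-yl acetate | ICC[C@@H]1C(=C)CC[C@@H]2[C@](C)(COC(C)=O)CCC[C@@]12C | intermediate
19 | 3-bromofuran-2(5H)-one | O=C1OCC=C1Br | starting material
20 | (4R,5S,9R,10S)-19-acetoxy-13,14,15,16-tetranorlabd-8(17)-en-12-ylzinc iodide | I[Zn]CC[C@@H]1C(=C)CC[C@@H]2[C@](C)(COC(C)=O)CCC[C@@]12C | intermediate
21 | (4R,5S,9R,10S)-19-acetoxylabda-8(17),13-dien-16,15-olide (CNP0350004.2) | C=C1CC[C@@H]2[C@](C)(COC(C)=O)CCC[C@@]2(C)[C@@H]1CCC1=CCOC1=O | target

Total steps: 13. Longest linear sequence: 13 steps (1 to 21).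

Steps most likely to fail

Step 7. The C10 cation may be lost to proton loss or to isomerisation of the alkylidene anhydride before the enol lactone captures it. Facial selectivity at C10 may also be poor, or the acylation may not follow the first ring closure. The fallback is the known anionic Michael–Claisen annulation. It sets out from 8. Fischer esterification (MeOH, cat. H2SO4, rt) of the two unhindered carboxyl groups should give dimethyl 2-[(6R)-6-carboxy-6-methyl-8-oxononan-2-ylidene]butanedioate F1. KOtBu (3 equiv, THF/t-BuOH) should then effect Michael addition of the C5 enolate to C10 and Claisen condensation of C7 onto the C8 ester, giving the 12-methyl ester of 6,8-dioxo-13,14,15,16,17-pentanorlabdane-12,19-dioic acid F2. Ac2O/NaOAc lactonises the only free acid (C19) onto the C6 enol to give the 12-methyl ester of 11 F3. Hydrogenation and DBU as in step 8 give the 12-methyl ester of 14 F4, and LiOH (THF/H2O) comes back to the route at 14. The C10 configuration is then no longer tether-controlled and diastereomers may need separation.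

Step 3. The methyl ketone product may be oxygenated further under the same conditions, and the hydroperoxide may collapse unselectively. The fallback separates hydroxylation from cleavage. It sets out from 3: LiN(iPr)2 (THF, −78 °C) followed by 2-(benzenesulfonyl)-3-phenyloxaziridine should give (2R)-6-hydroxy-2,6-dimethyl-2-(prop-2-en-1-yl)cyclohexan-1-one F5, and NaIO4 (MeOH/H2O) cleaves this α-ketol and comes back at 4.

Step 8. The lactone may open before the alkene is reduced, the β-elimination may stall at the saturated lactone, or the C8 ketone may be over-reduced. The fallback replaces hydrogenation by sulfur chemistry. It sets out from 11: thiophenol and Et3N (CH2Cl2) add to C6 and expel the C19 carboxylate to give 6-(phenylsulfanyl)-8-oxo-13,14,15,16,17-pentanorlabd-6-ene-12,19-dioic acid F6, and sponge Ni (skeletal nickel, EtOH) removes sulfur and saturates the enone, coming back at 14.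

Further compounds
F1 | step 7 | dimethyl 2-[(6R)-6-carboxy-6-methyl-8-oxononan-2-ylidene]butanedioate | CC(=O)C[C@@](C)(CCCC(C)=C(CC(=O)OC)C(=O)OC)C(=O)O
F2 | step 7 | 12-methyl ester of 6,8-dioxo-13,14,15,16,17-pentanorlabdane-12,19-dioic acid (C4, C5, C9, C10 arranged as in 14) | COC(=O)C[C@@H]1C(=O)CC(=O)[C@@H]2[C@](C)(C(=O)O)CCC[C@@]12C
F3 | step 7 | 12-methyl ester of 11 | O=C1OC2=CC(=O)[C@@H](CC(=O)OC)[C@]3(C)CCC[C@]1(C)[C@@H]23
F4 | step 7 | 12-methyl ester of 14 | COC(=O)C[C@@H]1C(=O)CC[C@@H]2[C@](C)(C(=O)O)CCC[C@@]12C
F5 | step 3 | (2R)-6-hydroxy-2,6-dimethyl-2-(prop-2-en-1-yl)cyclohexan-1-one | C=CC[C@@]1(C)CCCC(C)(O)C1=O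
F6 | step 8 | 6-(phenylsulfanyl)-8-oxo-13,14,15,16,17-pentanorlabd-6-ene-12,19-dioic acid (C4, C5, C9, C10 arranged as in 14) | OC(=O)C[C@@H]1C(=O)C=C(Sc3ccccc3)[C@@H]2[C@](C)(C(=O)O)CCC[C@@]12C
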